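**Plan**
- Retrosynthesis: after removal of the two MOM groups, ring A is cut at C4a–C5 and C7–C8; this frees C5–C6–C7 as an oxygenated malonate diester and leaves ring C as a chiral 6-alkyl-2-aryl-2,3-dihydropyran-4-one.
- The pyranone is cut further at C8–C8a (homoprenyl Grignard reagent) and at C2–C3 and O1–C8a (aryl aldehyde plus siloxydiene).
- Enabling feature: ring A bears oxygen on the alternate carbons C5, C7 and C8a, a further oxygen on C6 and the prenyl group on C8. It is therefore a cyclised 1,3,5-tricarbonyl array whose C5–C6–C7 part is a malonate and whose C4a and C8 are the two nucleophilic ends of the vinylogous enolate of ring C; closing ring A on the finished ring C also fixes which oxygen is O1.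
- Forward order: ring C (asymmetric hetero-Diels–Alder reaction), then the C8 side chain (conjugate addition, re-oxidation), then ring A in one operation (double Claisen condensation with reductive aromatisation), then deprotection.
- Stereochemistry: the single stereocentre C2 (S) is set by the titanium–BINOL catalyst in the hetero-Diels–Alder step and kept because the O1–C2 bond is never broken afterwards.

Key step: step 6

Assumption: the (S)-BINOL–Ti(OiPr)4 catalyst is taken to direct the enol silane to the Si face of the aryl aldehyde, the sense known for allylstannane additions with this catalyst; if the opposite sense is found, (R)-BINOL is used.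
Remark: a malonate with a hydrogen on its central carbon is far more acidic than the pyranone and would only protonate the dienolate, so the three-carbon unit is used one oxidation level higher, as a hydrogen-free bis(MOM) ketal, and ring A is aromatised by zinc in the same flask.

Step 1
Reactants: 1 4-hydroxybenzaldehyde
Product: 2 4-(methoxymethoxy)benzaldehyde
Conditions: MOMCl, iPr2NEt, CH2Cl2, 0 → 25 °C
Reagents that add atoms: chloromethyl methyl ether, COCCl
Why: O-alkylation of the phenol with the reactive α-chloro ether (Williamson-type etherification) gives a MOM ether that is stable to the bases and organometallics used later and is removed by acid at the end.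

Step 2
Reactants: 2 4-(methoxymethoxy)benzaldehyde; 3 (E)-1-methoxy-3-(trimethylsilyloxy)buta-1,3-diene
Product: 5 (S)-2-[4-(methoxymethoxy)phenyl]-2,3-dihydro-4H-pyran-4-one, via silylated aldol adduct 4 (not isolated)
Conditions: Ti(OiPr)4 (10 mol %), (S)-BINOL (20 mol %), 4 Å MS, Et2O, −20 °C; then CF3CO2H (cat.), CH2Cl2, 0 °C
Reagents that add atoms: none
Why: Catalytic asymmetric hetero-Diels–Alder reaction by the Mukaiyama aldol/cyclisation pathway, in which the chiral titanium–BINOL Lewis acid lets the enol silane add to the Si face of the aldehyde and so sets C2 as S, after which acid closes ring C by addition–elimination with loss of methanol; the product should be recrystallised if enantiomeric enrichment is needed.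

Step 3
Reactants: 5 (S)-2-[4-(methoxymethoxy)phenyl]-2,3-dihydro-4H-pyran-4-one; 6 5-bromo-2-methylpent-2-ene
Product: 8 trimethyl{[(2S,6R)-2-[4-(methoxymethoxy)phenyl]-6-(4-methylpent-3-enyl)-3,6-dihydro-2H-pyran-4-yl]oxy}silane, via Grignard reagent 7 (not isolated)
Conditions: 6, Mg, THF, 25 °C; then CuBr·SMe2 (10 mol %), TMSCl, 5, THF, −78 → −40 °C; Et3N, aq NaHCO3
Reagents that add atoms: chlorotrimethylsilane, C[Si](C)(C)Cl
Why: Copper-catalysed conjugate addition of the Grignard reagent, accelerated and trapped by TMSCl, places the side chain on pyranone C6 by axial attack anti to the C2 aryl group (C6 becomes R, a centre removed again in step 4) and fixes the enolate as the C4–C5 enol silane.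

Step 4
Reactants: 8 trimethyl{[(2S,6R)-2-[4-(methoxymethoxy)phenyl]-6-(4-methylpent-3-enyl)-3,6-dihydro-2H-pyran-4-yl]oxy}silane
Product: 9 (S)-2-[4-(methoxymethoxy)phenyl]-6-(4-methylpent-3-enyl)-2,3-dihydro-4H-pyran-4-one
Conditions: Pd(OAc)2 (1.05 equiv), MeCN, 25 °C
Reagents that add atoms: none
Why: Saegusa–Ito oxidation, in which the divalent palladium enolate at C5 can undergo β-hydride elimination only towards C6, so the enone returns regiospecifically as the 6-alkyl dihydropyranone while C2 and the trisubstituted alkene stay untouched.

Step 5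
Reactants: 10 diethyl 2,2-dihydroxymalonate
Product: 11 diethyl 2,2-bis(methoxymethoxy)malonate
Conditions: MOMCl (3 equiv), iPr2NEt (4 equiv), Bu4NI (cat.), CH2Cl2, 0 → 40 °C
Reagents that add atoms: chloromethyl methyl ether, COCCl
Why: Double O-alkylation of the hydrate of a strongly electron-poor ketone, the usual way to ketals of such ketones because acid-catalysed ketalisation fails, gives a malonate with no α-hydrogen whose two ester groups remain good Claisen acceptors.

Step 6
Reactants: 9 (S)-2-[4-(methoxymethoxy)phenyl]-6-(4-methylpent-3-enyl)-2,3-dihydro-4H-pyran-4-one; 11 diethyl 2,2-bis(methoxymethoxy)malonate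
Product: 14 (S)-5,7-dihydroxy-6-(methoxymethoxy)-2-[4-(methoxymethoxy)phenyl]-8-(3-methylbut-2-enyl)chroman-4-one, via lithium dienolate 12 (not isolated), via bis(methoxymethoxy) dienone 13 (not isolated)
Conditions: LiN(SiMe3)2 (0.95 equiv), THF, −78 → −30 °C; 11 (1.2 equiv), −78 °C; LiN(SiMe3)2 (1.3 equiv), −78 → 0 °C; AcOH, −78 °C; Zn dust, 0 → 25 °C
Reagents that add atoms: none
Why: Proposed new method: the linearly conjugated lithium dienolate 12, formed by proton loss from the first side-chain carbon (the future C8), is acylated at C8 or at pyranone C5 (the future C4a) by one ester group of 11, the liberated ethoxide or the second portion of amide regenerates a vinylogous enolate, and its remaining nucleophilic carbon attacks the second ester to close ring A, giving after the acid quench the 6,6-dialkoxy dienone 13, which zinc reduces with loss of one methoxymethoxide so that ring A aromatises to the 5,7-diphenol. The closest known reaction types are the Claisen acylation of ketone enolates by oxalate-type esters, the base-mediated Dieckmann cyclisation of triketo esters to phloroglucinols and the zinc reduction of quinone monoketals to alkoxyphenols. Ring A closes by 6-exo-trig attack on the ester carbonyl (enolexo or enolendo according to which carbon was acylated first, both favourable for a six-membered ring), and either order gives the same ring. No stereocentre is formed, and C2 is kept because only the C3 enolate can open ring C by E1cB and it stays scarce at low temperature and is quenched cold. The step needs proton removal at C8 and not at C3, which the substrate supplies through the greater stability of the conjugated dienolate once slightly sub-stoichiometric base allows proton exchange; it also needs C- and not O-acylation, which the reversibility of ester exchange and the irreversible formation of the stabilised triketone enolate secure. Because the central carbon of 11 bears no hydrogen, the malonate cannot protonate the dienolate.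

Step 7
Reactants: 14 (S)-5,7-dihydroxy-6-(methoxymethoxy)-2-[4-(methoxymethoxy)phenyl]-8-(3-methylbut-2-enyl)chroman-4-one
Product: 15 nirurinetin
Conditions: HCl (1.25 M in MeOH), 40 °C
Reagents that add atoms: none
Why: Acid-catalysed acetal exchange with methanol cleaves both aryl MOM ethers, while the flavanone, which is configurationally stable in acid, and the prenyl group should survive these mild conditions.

**Compound list**
1 | 4-hydroxybenzaldehyde | O=Cc1ccc(O)cc1 | starting material
2 | 4-(methoxymethoxy)benzaldehyde | COCOc1ccc(C=O)cc1 | intermediate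
3 | (E)-1-methoxy-3-(trimethylsilyloxy)buta-1,3-diene | CO/C=C/C(=C)O[Si](C)(C)C | starting material
4 | (S,E)-1-methoxy-5-[4-(methoxymethoxy)phenyl]-5-(trimethylsilyloxy)pent-1-en-3-one | CO/C=C/C(=O)C[C@H](O[Si](C)(C)C)c1ccc(OCOC)cc1 | intermediate
5 | (S)-2-[4-(methoxymethoxy)phenyl]-2,3-dihydro-4H-pyran-4-one | O=C1C[C@@H](c2ccc(OCOC)cc2)OC=C1 | intermediate
6 | 5-bromo-2-methylpent-2-ene | CC(C)=CCCBr | starting material
7 | (4-methylpent-3-enyl)magnesium bromide | CC(C)=CCC[Mg]Br | intermediate
8 | trimethyl{[(2S,6R)-2-[4-(methoxymethoxy)phenyl]-6-(4-methylpent-3-enyl)-3,6-dihydro-2H-pyran-4-yl]oxy}silane | C[Si](C)(C)OC1=C[C@@H](CCC=C(C)C)O[C@H](c2ccc(OCOC)cc2)C1 | intermediate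
9 | (S)-2-[4-(methoxymethoxy)phenyl]-6-(4-methylpent-3-enyl)-2,3-dihydro-4H-pyran-4-one | CC(C)=CCCC1=CC(=O)C[C@@H](c2ccc(OCOC)cc2)O1 | intermediate
10 | diethyl 2,2-dihydroxymalonate (hydrate of diethyl oxomalonate) | CCOC(=O)C(O)(O)C(=O)OCC | starting material
11 | diethyl 2,2-bis(methoxymethoxy)malonate | CCOC(=O)C(OCOC)(OCOC)C(=O)OCC | intermediate
12 | lithium (2S)-2-[4-(methoxymethoxy)phenyl]-6-(4-methylpent-3-enylidene)-3,6-dihydro-2H-pyran-4-olate (geometry of the exocyclic alkene not defined) | [Li+].[O-]C1=CC(=CCC=C(C)C)O[C@H](c2ccc(OCOC)cc2)C1 | intermediate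
13 | (2S)-7-hydroxy-6,6-bis(methoxymethoxy)-2-[4-(methoxymethoxy)phenyl]-8-(3-methylbut-2-enyl)-2,3-dihydro-4H-chromene-4,5(6H)-dione | CC(C)=CCC1=C(O)C(OCOC)(OCOC)C(=O)C2=C1O[C@H](c1ccc(OCOC)cc1)CC2=O | intermediate
14 | (S)-5,7-dihydroxy-6-(methoxymethoxy)-2-[4-(methoxymethoxy)phenyl]-8-(3-methylbut-2-enyl)chroman-4-one | CC(C)=CCc1c(O)c(OCOC)c(O)c2c1O[C@H](c1ccc(OCOC)cc1)CC2=O | intermediate
15 | nirurinetin, (S)-5,6,7-trihydroxy-2-(4-hydroxyphenyl)-8-(3-methylbut-2-enyl)chroman-4-one | CC(C)=CCc1c(O)c(O)c(O)c2c1O[C@H](c1ccc(O)cc1)CC2=O | target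

**Step count**
Total: 7 steps. Longest linear sequence: 6 steps (1, 2, 3, 4, 6, 7); step 5 prepares the three-carbon partner.

**Steps most likely to fail**

1. Step 6. What may go wrong: proton removal at C3 instead of C8, followed by acylation at C3 or by E1cB opening of ring C with loss of the C2 configuration; the second Claisen closure may also stall at the open keto ester.
Fallback, with known reaction types only, from 8 back to 14: the two carbon–carbon bonds are made one after the other through enolates whose position is fixed by structure. Cleavage of enol silane 8 with MeLi (THF, 0 °C) gives the regiodefined lithium enolate F1. Its C5 (the future C4a) is acylated by 11 at −78 °C in a Claisen condensation with a non-enolisable ester, giving the C-acylated tetrahydropyranone F2. Selenenylation of the preformed sodium enolate of F2 with PhSeCl at −78 °C, where the enolate outruns the alkene, gives the selenide F3. Oxidation with H2O2 leads by selenoxide syn-elimination, possible only towards C6, to the 5-acyl dihydropyranone F4. In F4 the C8 hydrogens are vinylogous to two carbonyl groups and far more acidic than those at C3, so LiN(SiMe3)2 (2 equiv, THF, −78 → 0 °C) removes a C8 proton only and the anion closes ring A on the remaining ester (Dieckmann condensation) to give 13, which is reduced in the same flask with Zn/AcOH to 14.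

2. Step 5. What may go wrong: loss of water from the gem-diol under base returns the ketone, so alkylation stops at the mono-ether or does not start.
Fallback, from 10 back to 15: the diol is silylated instead of alkylated, so that no alkoxide is formed. TESOTf/2,6-lutidine (CH2Cl2, −78 → 0 °C) gives the silyl ketal F5. F5 replaces 11 in step 6 and should give, through the bis(silyloxy) dienone F6 and the zinc reduction, the 6-silyl ether F7. The conditions of step 7 then remove the silyl and the MOM group together to give 15.

3. Step 7. What may go wrong: acid-catalysed addition of the C7 hydroxyl to the prenyl double bond (chroman formation) and acid-promoted opening of ring C during the slower cleavage of the hindered C6 acetal.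
Fallback, from 14 back to 15: the MOM ethers are exchanged for silyl ethers without free protic acid. TMSOTf/2,2'-bipyridyl (MeCN, 0 °C) converts the aryl MOM ethers and the free phenols into the persilylated flavanone F8, which is hydrolysed to 15 by water at neutral pH on work-up.

**Further compounds**
F1 | step 6 | lithium (2S,6R)-2-[4-(methoxymethoxy)phenyl]-6-(4-methylpent-3-enyl)-3,6-dihydro-2H-pyran-4-olate | [Li+].[O-]C1=C[C@@H](CCC=C(C)C)O[C@H](c2ccc(OCOC)cc2)C1
F2 | step 6 | ethyl 3-[(2R,6S)-6-[4-(methoxymethoxy)phenyl]-2-(4-methylpent-3-enyl)-4-oxooxan-3-yl]-2,2-bis(methoxymethoxy)-3-oxopropanoate (ring C3 epimeric or enolised) | CCOC(=O)C(OCOC)(OCOC)C(=O)C1C(=O)C[C@@H](c2ccc(OCOC)cc2)O[C@@H]1CCC=C(C)C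
F3 | step 6 | ethyl 3-[(2R,6S)-6-[4-(methoxymethoxy)phenyl]-2-(4-methylpent-3-enyl)-4-oxo-3-(phenylselanyl)oxan-3-yl]-2,2-bis(methoxymethoxy)-3-oxopropanoate (ring C3 not defined) | CCOC(=O)C(OCOC)(OCOC)C(=O)C1([Se]c2ccccc2)C(=O)C[C@@H](c2ccc(OCOC)cc2)O[C@@H]1CCC=C(C)C
F4 | step 6 | ethyl 3-[(2S)-2-[4-(methoxymethoxy)phenyl]-6-(4-methylpent-3-enyl)-4-oxo-2,3-dihydro-4H-pyran-5-yl]-2,2-bis(methoxymethoxy)-3-oxopropanoate | CCOC(=O)C(OCOC)(OCOC)C(=O)C1=C(CCC=C(C)C)O[C@H](c2ccc(OCOC)cc2)CC1=O
F5 | step 5 | diethyl 2,2-bis(triethylsilyloxy)malonate | CCOC(=O)C(O[Si](CC)(CC)CC)(O[Si](CC)(CC)CC)C(=O)OCC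
F6 | step 5 | (2S)-7-hydroxy-2-[4-(methoxymethoxy)phenyl]-8-(3-methylbut-2-enyl)-6,6-bis(triethylsilyloxy)-2,3-dihydro-4H-chromene-4,5(6H)-dione | CC(C)=CCC1=C(O)C(O[Si](CC)(CC)CC)(O[Si](CC)(CC)CC)C(=O)C2=C1O[C@H](c1ccc(OCOC)cc1)CC2=O
F7 | step 5 | (S)-5,7-dihydroxy-2-[4-(methoxymethoxy)phenyl]-8-(3-methylbut-2-enyl)-6-(triethylsilyloxy)chroman-4-one | CC(C)=CCc1c(O)c(O[Si](CC)(CC)CC)c(O)c2c1O[C@H](c1ccc(OCOC)cc1)CC2=O
F8 | step 7 | (S)-8-(3-methylbut-2-enyl)-5,6,7-tris(trimethylsilyloxy)-2-[4-(trimethylsilyloxy)phenyl]chroman-4-one | CC(C)=CCc1c(O[Si](C)(C)C)c(O[Si](C)(C)C)c(O[Si](C)(C)C)c2c1O[C@H](c1ccc(O[Si](C)(C)C)cc1)CC2=O
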